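**Retrosynthetic overview**

1. Both aryl alkyl ethers are cut first. The oxolane core takes up the two antipodal α-aryloxy ketones one at a time from lactate-derived α-mesyloxy ketones (SN2, inversion), and each ketone is reduced under Felkin–Anh control to the threo carbinol.
2. The C2–aryl bond (ring A) is cut next: ipso-arylation of the cyclic oxocarbenium ion of a 5-aryl-3,4-dimethyl lactol, anti to the C3 methyl.
3. The lactol is cut at O1–C2 and C2–C3. A tether-directed branched hydroformylation of a syn homoallylic alcohol places a formyl carbon (C2, from CO) on C3 and the C5 oxygen closes onto it. This oxolane is the only ring that is built (step 3); all benzene rings are bought.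
4. Enabling feature: O1 sits on C5, homoallylic to C3 and 1,4 to C2. As the free C5–OH it first carries a temporary O–P bond (Ph2P–O–C5) that steers rhodium to C3 through a six-membered chelate; the same oxygen then adds to the new C2 aldehyde as a five-membered hemiacetal. A tosylate on ring B keeps the C5–O bond from ionizing later.
5. The C4/C5 stereodiad comes from a catalytic asymmetric (Z)-crotylboration of O-tosylvanillin.

Key step: step 3

Remark on the structure: CIP analysis of the target gives a (2S,3S,4S,5R)-oxolane (2,3-trans, 3,4-trans, 4,5-cis; ring A = guaiacyl ring on C2, ring B = guaiacyl ring on C5). The ring-A ether chain is (1R,2R)-threo and the ring-B ether chain is (1S,2S)-threo, so the two antipodal chains are installed separately, from (S)- and (R)-lactate.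

**Route**

Step 1
Reactants: 1 vanillin
Product: 2 4-formyl-2-methoxyphenyl 4-methylbenzenesulfonate (O-tosylvanillin)
Conditions: TsCl, K2CO3, acetone, rt
Reagents that add atoms: 4-methylbenzenesulfonyl chloride (TsCl), Cc1ccc(cc1)S(Cl)(=O)=O
Why: O-sulfonylation of the phenol; the tosylate is kept until step 12 because it makes ring B electron-poor, so that the C5 benzylic C–O bond cannot ionize under the Lewis acid of step 5.

Step 2
Reactants: 2 O-tosylvanillin; 3 (Z)-crotylboronic acid pinacol ester
Product: 4 4-[(1R,2S)-1-hydroxy-2-methylbut-3-en-1-yl]-2-methoxyphenyl 4-methylbenzenesulfonate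
Conditions: (R)-TRIP [(R)-3,3'-bis(2,4,6-triisopropylphenyl)-1,1'-binaphthyl-2,2'-diyl hydrogen phosphate] (5 mol %), toluene, 4 Å molecular sieves, −30 °C; aq. NaHCO3
Reagents that add atoms: none
Why: Chiral Brønsted acid catalysed crotylboration through a closed Zimmerman–Traxler chair; the (Z)-crotyl geometry should give the syn relationship (future C4/C5 cis) and the (R)-phosphoric acid is expected to direct attack to the Re face of the aldehyde, setting the carbinol carbon as R and the methyl-bearing carbon as S.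

Step 3
Reactants: 4 syn homoallylic alcohol
Product: 7 (3S,4S,5R)-5-[3-methoxy-4-(tosyloxy)phenyl]-3,4-dimethyloxolan-2-ol (lactol; both anomers), via tethered diphenylphosphinite 5 (not isolated), via branched hydroxy aldehyde 6 (not isolated)
Conditions: Rh(CO)2(acac) (1 mol %), Ph2POMe (10 mol %), CO/H2 (1:1, 20 bar), 4 Å molecular sieves, THF, 40 °C; then DBU (10 mol %), CH2Cl2, rt
Reagents that add atoms: carbon monoxide, [C-]#[O+]
Why: Exchange of catalytic Ph2POMe with the C5 hydroxyl gives phosphinite 5, whose phosphorus holds rhodium so that Rh–H adds across the vinyl group through a six-membered chelate (Rh on C3); CO insertion and hydrogenolysis give the branched aldehyde, and alcohol exchange releases hydroxy aldehyde 6 and frees the tether for the next turnover. The closest known reaction type is the branched-selective hydroformylation of homoallylic alcohols with a catalytic, reversibly bound phosphinite directing group, which likewise ends in γ-lactols. The oxolane ring closes by 5-exo-trig addition of the C5 hydroxyl oxygen to the new formyl carbon (O1–C2), a spontaneous hemiacetalization of a γ-hydroxy aldehyde. C3 is the new stereocenter that matters: whatever the kinetic ratio from the chelated hydride insertion, C3 is α to the masked aldehyde, so the DBU treatment should equilibrate it through the open chain to the methyl trans to the C4 methyl; C2 is formed as an anomeric mixture on purpose because it is planarized in step 5. The step needs branched instead of linear regioselectivity, against the normal preference of a terminal alkene with an allylic branch; the six- versus seven-membered chelate imposed by the temporary O–P tether is what secures it, and C4 and C5 are not touched.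

Step 4
Reactants: 8 [4-(benzyloxy)-3-methoxyphenyl]boronic acid
Product: 9 potassium [4-(benzyloxy)-3-methoxyphenyl]trifluoroborate
Conditions: KHF2 (aq.), MeOH, rt
Reagents that add atoms: potassium hydrogen difluoride (KHF2), [K+].[F-].F
Why: Standard conversion of a boronic acid into its trifluoroborate salt, which gives a weighable, stoichiometrically exact aryl nucleophile for step 5.

Step 5
Reactants: 7 lactol; 9 aryltrifluoroborate
Product: 10 (2S,3S,4S,5R)-2-[4-(benzyloxy)-3-methoxyphenyl]-5-[3-methoxy-4-(tosyloxy)phenyl]-3,4-dimethyloxolane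
Conditions: BF3·OEt2 (3 equiv), CH2Cl2/MeCN, −40 → 0 °C
Reagents that add atoms: none
Why: Lewis acid mediated coupling of an organotrifluoroborate with an acetal-type electrophile (Friedel–Crafts-type ipso substitution): BF3 ionizes the lactol to the cyclic oxocarbenium ion with the O1–C2 bond intact and turns 9 into the aryldifluoroborane, whose ipso carbon should attack C2 anti to the adjacent C3 methyl, giving the 2,3-trans, 2,5-cis oxolane, which is also the more stable C2 epimer.

Step 6
Reactants: 10 benzyl ether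
Product: 11 4-[(2S,3S,4S,5R)-5-[3-methoxy-4-(tosyloxy)phenyl]-3,4-dimethyloxolan-2-yl]-2-methoxyphenol
Conditions: H2 (1 atm), Pd/C (10 wt % palladium on carbon), EtOAc, rt
Reagents that add atoms: none
Why: Hydrogenolysis of the benzyl aryl ether under neutral conditions, done here before any reducible α-aryloxy ketone is present; the aryl tosylate and the ring benzylic C–O bonds are expected to survive.

Step 7
Reactants: 12 ethyl (S)-lactate
Product: 13 (S)-2-hydroxy-N-methoxy-N-methylpropanamide
Conditions: MeNHOMe·HCl, iPrMgCl, THF, −20 → 0 °C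
Reagents that add atoms: N,O-dimethylhydroxylamine hydrochloride, CNOC.Cl
Why: Ester aminolysis by the magnesium amide of the hydroxylamine (Weinreb amide formation); the lactate stereocenter is not involved.

Step 8
Reactants: 13 Weinreb amide; 14 3,4-dimethoxyphenylmagnesium bromide
Product: 15 (S)-1-(3,4-dimethoxyphenyl)-2-hydroxypropan-1-one
Conditions: 14 (2.5 equiv), THF, 0 °C → rt; aq. NH4Cl
Reagents that add atoms: none
Why: Grignard addition to a Weinreb amide stops at the chelated tetrahedral intermediate (one equivalent is spent on the free hydroxyl), so the ketone is released only on work-up and the α-stereocenter is retained.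

Step 9
Reactants: 15 (S)-hydroxy ketone
Product: 16 (S)-1-(3,4-dimethoxyphenyl)-1-oxopropan-2-yl methanesulfonate
Conditions: MsCl, Et3N, CH2Cl2, 0 °C
Reagents that add atoms: methanesulfonyl chloride (MsCl), CS(Cl)(=O)=O
Why: O-sulfonylation with retention (the C–O bond is not broken) gives an SN2-active α-keto secondary mesylate.

Step 10
Reactants: 11 ring-A phenol; 16 (S)-mesylate
Product: 17 (2R)-1-(3,4-dimethoxyphenyl)-2-[2-methoxy-4-[(2S,3S,4S,5R)-5-[3-methoxy-4-(tosyloxy)phenyl]-3,4-dimethyloxolan-2-yl]phenoxy]propan-1-one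
Conditions: K2CO3, DMF, rt
Reagents that add atoms: none
Why: Williamson ether synthesis by SN2 displacement of the carbonyl-activated mesylate with the phenoxide; inversion turns the (S)-mesylate into the (R)-aryl ether.

Step 11
Reactants: 17 ring-A ketone
Product: 18 4-[(2R,3S,4S,5S)-5-[4-[(1R,2R)-1-(3,4-dimethoxyphenyl)-1-hydroxypropan-2-yl]oxy-3-methoxyphenyl]-3,4-dimethyloxolan-2-yl]-2-methoxyphenyl 4-methylbenzenesulfonate
Conditions: LiBH(s-Bu)3, THF, −78 °C; aq. NH4Cl
Reagents that add atoms: none
Why: Felkin–Anh controlled reduction: a bulky, poorly chelating hydride should add anti to the α-aryloxy group and past the α-hydrogen, which gives the threo (1R,2R) carbinol from the (2R) ketone.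

Step 12
Reactants: 18 aryl tosylate
Product: 19 (1R,2R)-1-(3,4-dimethoxyphenyl)-2-[4-[(2S,3S,4S,5R)-5-(4-hydroxy-3-methoxyphenyl)-3,4-dimethyloxolan-2-yl]-2-methoxyphenoxy]propan-1-ol
Conditions: KOH, MeOH/THF, 60 °C; aq. NH4Cl
Reagents that add atoms: none
Why: Hydroxide cleaves the aryl sulfonate at sulfur (S–O cleavage); the oxolane, the aryl ethers and the secondary carbinol, now no longer an epimerizable ketone, are stable to base at this temperature.

Step 13
Reactants: 20 methyl (R)-lactate
Product: 21 (R)-2-hydroxy-N-methoxy-N-methylpropanamide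
Conditions: MeNHOMe·HCl, iPrMgCl, THF, −20 → 0 °C
Reagents that add atoms: N,O-dimethylhydroxylamine hydrochloride, CNOC.Cl
Why: Weinreb amide formation as in step 7, in the antipodal series.

Step 14
Reactants: 21 Weinreb amide; 14 3,4-dimethoxyphenylmagnesium bromide
Product: 22 (R)-1-(3,4-dimethoxyphenyl)-2-hydroxypropan-1-one
Conditions: 14 (2.5 equiv), THF, 0 °C → rt; aq. NH4Cl
Reagents that add atoms: none
Why: Grignard addition to the Weinreb amide as in step 8, with retention at the α-carbon.

Step 15
Reactants: 22 (R)-hydroxy ketone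
Product: 23 (R)-1-(3,4-dimethoxyphenyl)-1-oxopropan-2-yl methanesulfonate
Conditions: MsCl, Et3N, CH2Cl2, 0 °C
Reagents that add atoms: methanesulfonyl chloride (MsCl), CS(Cl)(=O)=O
Why: O-sulfonylation with retention, as in step 9.

Step 16
Reactants: 19 ring-B phenol; 23 (R)-mesylate
Product: 24 (2S)-1-(3,4-dimethoxyphenyl)-2-[4-[(2R,3S,4S,5S)-5-[4-[(1R,2R)-1-(3,4-dimethoxyphenyl)-1-hydroxypropan-2-yl]oxy-3-methoxyphenyl]-3,4-dimethyloxolan-2-yl]-2-methoxyphenoxy]propan-1-one
Conditions: K2CO3, DMF, rt
Reagents that add atoms: none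
Why: Williamson ether synthesis (SN2, inversion) of the phenoxide, which carbonate forms selectively in the presence of the secondary alcohol; the (R)-mesylate gives the (S)-aryl ether.

Step 17
Reactants: 24 ring-B ketone
Product: 25 (1R,2R)-1-(3,4-dimethoxyphenyl)-2-[4-[(2S,3S,4S,5R)-5-[4-[(1S,2S)-1-(3,4-dimethoxyphenyl)-1-hydroxypropan-2-yl]oxy-3-methoxyphenyl]-3,4-dimethyloxolan-2-yl]-2-methoxyphenoxy]propan-1-ol (target)
Conditions: LiBH(s-Bu)3 (excess), THF, −78 °C; aq. NH4Cl
Reagents that add atoms: none
Why: Felkin–Anh controlled reduction as in step 11; the (2S) α-aryloxy center should direct hydride to give the threo (1S,2S) carbinol, and the existing chain only consumes one hydride equivalent as its alkoxide.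

**Compound list**

1 | vanillin (4-hydroxy-3-methoxybenzaldehyde) | COc1cc(C=O)ccc1O | starting material
2 | 4-formyl-2-methoxyphenyl 4-methylbenzenesulfonate | COc1cc(C=O)ccc1OS(=O)(=O)c1ccc(C)cc1 | intermediate
3 | (Z)-crotylboronic acid pinacol ester | C/C=C\CB1OC(C)(C)C(C)(C)O1 | starting material
4 | 4-[(1R,2S)-1-hydroxy-2-methylbut-3-en-1-yl]-2-methoxyphenyl 4-methylbenzenesulfonate | O[C@@H](c1ccc(OS(=O)(=O)c2ccc(C)cc2)c(OC)c1)[C@@H](C)C=C | intermediate
5 | 4-[(1R,2S)-1-(diphenylphosphanyloxy)-2-methylbut-3-en-1-yl]-2-methoxyphenyl 4-methylbenzenesulfonate (tethered substrate, not isolated) | c1ccc(cc1)P(c1ccccc1)O[C@@H](c1ccc(OS(=O)(=O)c2ccc(C)cc2)c(OC)c1)[C@@H](C)C=C | intermediate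
6 | 4-[(1R,2S,3S)-1-hydroxy-2,3-dimethyl-4-oxobutyl]-2-methoxyphenyl 4-methylbenzenesulfonate (not isolated) | O[C@@H](c1ccc(OS(=O)(=O)c2ccc(C)cc2)c(OC)c1)[C@@H](C)[C@H](C)C=O | intermediate
7 | (3S,4S,5R)-5-[3-methoxy-4-(tosyloxy)phenyl]-3,4-dimethyloxolan-2-ol (both anomers) | OC1O[C@@H](c2ccc(OS(=O)(=O)c3ccc(C)cc3)c(OC)c2)[C@@H](C)[C@@H]1C | intermediate
8 | [4-(benzyloxy)-3-methoxyphenyl]boronic acid | COc1cc(B(O)O)ccc1OCc1ccccc1 | starting material
9 | potassium [4-(benzyloxy)-3-methoxyphenyl]trifluoroborate | COc1cc(ccc1OCc1ccccc1)[B-](F)(F)F.[K+] | intermediate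
10 | (2S,3S,4S,5R)-2-[4-(benzyloxy)-3-methoxyphenyl]-5-[3-methoxy-4-(tosyloxy)phenyl]-3,4-dimethyloxolane | COc1cc(ccc1OCc1ccccc1)[C@H]1O[C@@H](c2ccc(OS(=O)(=O)c3ccc(C)cc3)c(OC)c2)[C@@H](C)[C@@H]1C | intermediate
11 | 4-[(2S,3S,4S,5R)-5-[3-methoxy-4-(tosyloxy)phenyl]-3,4-dimethyloxolan-2-yl]-2-methoxyphenol | COc1cc(ccc1O)[C@H]1O[C@@H](c2ccc(OS(=O)(=O)c3ccc(C)cc3)c(OC)c2)[C@@H](C)[C@@H]1C | intermediate
12 | ethyl (S)-lactate | CCOC(=O)[C@H](C)O | starting material
13 | (S)-2-hydroxy-N-methoxy-N-methylpropanamide | CON(C)C(=O)[C@H](C)O | intermediate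
14 | 3,4-dimethoxyphenylmagnesium bromide | COc1ccc([Mg]Br)cc1OC | starting material
15 | (S)-1-(3,4-dimethoxyphenyl)-2-hydroxypropan-1-one | COc1ccc(cc1OC)C(=O)[C@H](C)O | intermediate
16 | (S)-1-(3,4-dimethoxyphenyl)-1-oxopropan-2-yl methanesulfonate | COc1ccc(cc1OC)C(=O)[C@H](C)OS(C)(=O)=O | intermediate
17 | (2R)-1-(3,4-dimethoxyphenyl)-2-[2-methoxy-4-[(2S,3S,4S,5R)-5-[3-methoxy-4-(tosyloxy)phenyl]-3,4-dimethyloxolan-2-yl]phenoxy]propan-1-one | COc1ccc(cc1OC)C(=O)[C@@H](C)Oc1ccc(cc1OC)[C@H]1O[C@@H](c2ccc(OS(=O)(=O)c3ccc(C)cc3)c(OC)c2)[C@@H](C)[C@@H]1C | intermediate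
18 | 4-[(2R,3S,4S,5S)-5-[4-[(1R,2R)-1-(3,4-dimethoxyphenyl)-1-hydroxypropan-2-yl]oxy-3-methoxyphenyl]-3,4-dimethyloxolan-2-yl]-2-methoxyphenyl 4-methylbenzenesulfonate | COc1ccc(cc1OC)[C@@H](O)[C@@H](C)Oc1ccc(cc1OC)[C@H]1O[C@@H](c2ccc(OS(=O)(=O)c3ccc(C)cc3)c(OC)c2)[C@@H](C)[C@@H]1C | intermediate
19 | (1R,2R)-1-(3,4-dimethoxyphenyl)-2-[4-[(2S,3S,4S,5R)-5-(4-hydroxy-3-methoxyphenyl)-3,4-dimethyloxolan-2-yl]-2-methoxyphenoxy]propan-1-ol | COc1ccc(cc1OC)[C@@H](O)[C@@H](C)Oc1ccc(cc1OC)[C@H]1O[C@@H](c2ccc(O)c(OC)c2)[C@@H](C)[C@@H]1C | intermediate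
20 | methyl (R)-lactate | COC(=O)[C@@H](C)O | starting material
21 | (R)-2-hydroxy-N-methoxy-N-methylpropanamide | CON(C)C(=O)[C@@H](C)O | intermediate
22 | (R)-1-(3,4-dimethoxyphenyl)-2-hydroxypropan-1-one | COc1ccc(cc1OC)C(=O)[C@@H](C)O | intermediate
23 | (R)-1-(3,4-dimethoxyphenyl)-1-oxopropan-2-yl methanesulfonate | COc1ccc(cc1OC)C(=O)[C@@H](C)OS(C)(=O)=O | intermediate
24 | (2S)-1-(3,4-dimethoxyphenyl)-2-[4-[(2R,3S,4S,5S)-5-[4-[(1R,2R)-1-(3,4-dimethoxyphenyl)-1-hydroxypropan-2-yl]oxy-3-methoxyphenyl]-3,4-dimethyloxolan-2-yl]-2-methoxyphenoxy]propan-1-one | COc1ccc(cc1OC)[C@@H](O)[C@@H](C)Oc1ccc(cc1OC)[C@H]1O[C@@H](c2ccc(O[C@@H](C)C(=O)c3ccc(OC)c(OC)c3)c(OC)c2)[C@@H](C)[C@@H]1C | intermediate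
25 | (1R,2R)-1-(3,4-dimethoxyphenyl)-2-[4-[(2S,3S,4S,5R)-5-[4-[(1S,2S)-1-(3,4-dimethoxyphenyl)-1-hydroxypropan-2-yl]oxy-3-methoxyphenyl]-3,4-dimethyloxolan-2-yl]-2-methoxyphenoxy]propan-1-ol | COc1ccc(cc1OC)[C@@H](O)[C@@H](C)Oc1ccc(cc1OC)[C@H]1O[C@@H](c2ccc(O[C@@H](C)[C@@H](O)c3ccc(OC)c(OC)c3)c(OC)c2)[C@@H](C)[C@@H]1C | target

**Step count and risks**

Total step count: 17. Longest linear sequence: 10 steps (steps 1, 2, 3, 5, 6, 10, 11, 12, 16, 17).

Steps most likely to fail:

1. Step 3 (key step). The secondary benzylic alcohol may exchange onto phosphorus too slowly, so that undirected hydroformylation at the terminal carbon (linear aldehyde, six-membered lactol) competes; equilibration at C3 may also stay incomplete. The fallback sets out from 4 and comes back at 7 by known steps. Hydroboration of the vinyl group with 9-BBN and oxidation with NaBO3·4H2O would give 4-[(1R,2S)-1,4-dihydroxy-2-methylbutyl]-2-methoxyphenyl 4-methylbenzenesulfonate F1. Selective oxidation of the primary alcohol with TEMPO/PhI(OAc)2, which lactonizes through the lactol, would give the cis lactone 4-[(2R,3S)-3-methyl-5-oxooxolan-2-yl]-2-methoxyphenyl 4-methylbenzenesulfonate F2. Enolate methylation with LiN(iPr)2 and MeI, trans to the neighbouring methyl, would give 4-[(2R,3S,4S)-3,4-dimethyl-5-oxooxolan-2-yl]-2-methoxyphenyl 4-methylbenzenesulfonate F3. Partial reduction with iBu2AlH at −78 °C then returns to lactol 7.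

2. Step 5. The first-formed 2-aryl oxolane may reopen at C2 under BF3 and take up a second aryl group, the electron-rich aryl boron species may protodeboronate, or attack may come from the wrong face. The fallback sets out from 7 and comes back at 10 with the polarity of the aryl transfer changed. [4-(Benzyloxy)-3-methoxyphenyl]magnesium bromide F4 (from 4-bromo-1-(benzyloxy)-2-methoxybenzene and Mg, excess, THF, 0 °C) would add to the open hydroxy-aldehyde form of 7. This gives 4-[(1R,2S,3S,4RS)-4-[4-(benzyloxy)-3-methoxyphenyl]-1,4-dihydroxy-2,3-dimethylbutyl]-2-methoxyphenyl 4-methylbenzenesulfonate F5 as a mixture of carbinol epimers. Catalytic TsOH·H2O in CH2Cl2 should then ionize only the electron-rich ring-A carbinol, and the C5 hydroxyl closes the ring stereoconvergently to the 2,3-trans oxolane 10.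

3. Step 11 (the same concern holds for step 17). Lithium chelation between the carbonyl and the aryloxy oxygen may compete with the Felkin–Anh pathway and erode the threo selectivity. The fallback sets out from 17 and comes back at 18 with the control element changed from substrate to catalyst: Corey–Bakshi–Shibata reduction with (R)-2-methyl-CBS-oxazaborolidine and BH3·SMe2 in THF, the catalyst enantiomer expected to give the (1R) carbinol when the aryl group acts as the large substituent. For step 17 the (S)-catalyst would be used in the same way from 24 to 25. No new compound arises.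

Further compounds
F1 | step 3 | 4-[(1R,2S)-1,4-dihydroxy-2-methylbutyl]-2-methoxyphenyl 4-methylbenzenesulfonate | O[C@@H](c1ccc(OS(=O)(=O)c2ccc(C)cc2)c(OC)c1)[C@@H](C)CCO
F2 | step 3 | 4-[(2R,3S)-3-methyl-5-oxooxolan-2-yl]-2-methoxyphenyl 4-methylbenzenesulfonate | O=C1O[C@@H](c2ccc(OS(=O)(=O)c3ccc(C)cc3)c(OC)c2)[C@@H](C)C1
F3 | step 3 | 4-[(2R,3S,4S)-3,4-dimethyl-5-oxooxolan-2-yl]-2-methoxyphenyl 4-methylbenzenesulfonate | O=C1O[C@@H](c2ccc(OS(=O)(=O)c3ccc(C)cc3)c(OC)c2)[C@@H](C)[C@@H]1C
F4 | step 5 | [4-(benzyloxy)-3-methoxyphenyl]magnesium bromide | COc1cc([Mg]Br)ccc1OCc1ccccc1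
F5 | step 5 | 4-[(1R,2S,3S,4RS)-4-[4-(benzyloxy)-3-methoxyphenyl]-1,4-dihydroxy-2,3-dimethylbutyl]-2-methoxyphenyl 4-methylbenzenesulfonate | O[C@@H](c1ccc(OS(=O)(=O)c2ccc(C)cc2)c(OC)c1)[C@@H](C)[C@@H](C(O)c1ccc(OCc2ccccc2)c(OC)c1)C
F0 | step 11 | none | none
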